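A direct plan would reduce 4'-hydroxyacetophenone to the (R)-carbinol, ortho-formylate the phenol, alkylate it with a bromoketone acetal to the keto aldehyde A1, close ring B by an amine-catalysed intramolecular aldol to the hydroxy ketone A2, methylenate the ketone to the diol acetal A3, and finish by double tigloylation and acetal hydrolysis.
Its weakest step would be the aldol ring closure (C2–C3): both ring stereocentres would rest on unproven catalyst control, and A2, a β-hydroxy ketone with an acidic C2–H, would be prone to epimerisation, retro-aldol cleavage and dehydration to the aromatic benzofuran.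
The methylenation of A2 would be the step least welcome on late material: a hindered, enolisable α-aryloxy ketone between an acetal and a free β-hydroxyl invites retro-aldol cleavage and elimination.
Three further steps would go into the bromoketone acetal and the acylating agent with no gain in complexity, and the formylation would expose a para-hydroxybenzylic carbinol to quinone methide formation and racemisation.

Plan of the new route
The retrosynthesis cuts the formyl C–C bond (back to a 1-bromovinyl group), then both ester C–O bonds, then O1–C2 and C–Br together, which opens ring B to a phenol carrying a terminal allene, and last the C3–C2 bond back to 5-acetylsalicylaldehyde.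
Enabling feature: C2 of ring B carries O1 and the carbon Cα that bears the exocyclic =CH2 and the formyl group, so C2, Cα and CH2 are the three carbons of a terminal allene, and O1–C2 plus Cα–X are the two bonds of a 1,2-addition across its inner double bond.
Ring A is bought as the phenol; ring B is the only ring made and closes by C–O bond formation at O1–C2, after C3 has been set by reagent control. C2 then follows from C3, and the side-chain carbinol is set last by catalyst control.
No aldol, no ketone next to C2 and no olefination occur; the enal appears only in the last step, and tiglic acid is used as bought.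

Key step: step 4

Assumption: in step 3 the (R,R)-controller is taken to expose the Re face of the aldehyde (chair transition state, aryl group equatorial); if the sense is the reverse, the (S,S)-controller is used and nothing else changes.

Step 1
Reactants: 1 4'-hydroxyacetophenone
Product: 2 5-acetyl-2-hydroxybenzaldehyde
Conditions: MgCl2, Et3N, (CH2O)n, MeCN, reflux; aq. HCl
Reagents that add atoms: paraformaldehyde (formaldehyde), C=O
Why: Casnati–Skattebøl ortho-formylation, in which the magnesium phenoxide delivers formaldehyde to one of the two equivalent ortho positions and a second formaldehyde oxidises the benzylic alkoxide by hydride transfer, while the methyl ketone is not enolised by triethylamine; no stereocentre is formed.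

Step 2
Reactants: 2 5-acetyl-2-hydroxybenzaldehyde
Product: 3 5-acetyl-2-{[tert-butyl(dimethyl)silyl]oxy}benzaldehyde
Conditions: tBuMe2SiCl, imidazole, DMF, rt
Reagents that add atoms: tert-butyl(chloro)dimethylsilane, CC(C)(C)[Si](C)(C)Cl
Why: Imidazole-promoted silylation masks the acidic phenol for the boron reagent of step 3 and places on the phenol oxygen the silyl group that is later handed on to the C3 oxygen.

Step 3
Reactants: 3 5-acetyl-2-{[tert-butyl(dimethyl)silyl]oxy}benzaldehyde; 4 tributyl(propa-1,2-dien-1-yl)stannane
Product: 6 1-{3-[(1R)-1-{[tert-butyl(dimethyl)silyl]oxy}buta-2,3-dien-1-yl]-4-hydroxyphenyl}ethan-1-one, via aryl silyl ether carbinol 5 (not isolated)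
Conditions: (1R,2R)-N,N′-bis(p-toluenesulfonyl)-1,2-diphenylethane-1,2-diamine, BBr3, CH2Cl2, 0 °C → rt, evaporation; 4, CH2Cl2, 0 °C → rt; 3, −78 °C; pH 7 buffer; then NaH, THF, −20 → 0 °C; AcOH
Reagents that add atoms: tributyl(propa-1,2-dien-1-yl)stannane (4), C=C=C[Sn](CCCC)(CCCC)CCCC
Why: Asymmetric SE2′ propargylboration, in which the B-propargyl diazaborolidine made from 4 adds to the aldehyde (not to the less electrophilic aryl ketone) through a six-membered chair with the aryl group equatorial, the sulfonamide controller directing attack to the Re face so that C3 is set as (R) and the three-carbon unit emerges as the terminal allene; the sodium alkoxide of 5 then takes the silyl group from the neighbouring phenol oxygen (1,5 O→O silyl shift through a six-membered silicate, driven by the far less basic para-acetylphenoxide), which frees the phenol and protects the carbinol in the same flask.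

Step 4
Reactants: 6 1-{3-[(1R)-1-{[tert-butyl(dimethyl)silyl]oxy}buta-2,3-dien-1-yl]-4-hydroxyphenyl}ethan-1-one
Product: 7 1-[(2S,3S)-2-(1-bromoethenyl)-3-{[tert-butyl(dimethyl)silyl]oxy}-2,3-dihydro-1-benzofuran-5-yl]ethan-1-one
Conditions: Pd(OAc)2 (10 mol %), LiBr, p-benzoquinone, MeCN/AcOH, rt
Reagents that add atoms: lithium bromide, [Li+].[Br-]
Why: Divalent palladium adds bromide to the central allene carbon (bromopalladation) to give a 2-bromo-η3-allyl complex spanning C2, Cα and the terminal CH2, and the phenol oxygen then attacks the substituted allyl terminus C2 anti to the metal, releasing zerovalent palladium that benzoquinone reoxidises. The closest known reaction type is the palladium-catalysed intramolecular 1,2-oxidation of allenes that carry a tethered OH, CO2H or NHTs group, which gives 2-(1-bromovinyl) heterocycles. Ring B closes at O1–C2 in the 5-exo mode on the allyl terminus, since attack at the CH2 terminus would require a seven-membered ring. C2 is controlled by the C3 silyloxy centre: the two diastereomeric allyl complexes should interconvert by η3–η1–η3 slippage at the unsubstituted CH2 end, and the transition state that keeps the bromoallyl–palladium unit anti to the bulky silyloxy group leads to the trans (2S,3S) product. The step needs capture by the phenol in preference to acetate capture, β-elimination or oxidation of the phenol, and this is secured by the five-membered geometry, by the silyl ether at C3 (an ester there would be lost by β-acyloxy elimination to a 2-bromodiene) and by the para acetyl group, which keeps the phenol electron-poor. The 1-bromovinyl group so formed is the direct precursor of the α-methylene aldehyde.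

Step 5
Reactants: 7 1-[(2S,3S)-2-(1-bromoethenyl)-3-{[tert-butyl(dimethyl)silyl]oxy}-2,3-dihydro-1-benzofuran-5-yl]ethan-1-one
Product: 8 (1R)-1-[(2S,3S)-2-(1-bromoethenyl)-3-{[tert-butyl(dimethyl)silyl]oxy}-2,3-dihydro-1-benzofuran-5-yl]ethan-1-ol
Conditions: (S)-1-methyl-3,3-diphenyltetrahydro-1H,3H-pyrrolo[1,2-c][1,3,2]oxazaborole (15 mol %), BH3·SMe2, THF, −20 °C; MeOH
Reagents that add atoms: none
Why: Corey–Bakshi–Shibata reduction, in which the ketone binds the ring boron anti to the larger aryl group and the nitrogen-bound borane delivers hydride to the Si face to set the (1R) side-chain carbinol, while the vinyl bromide and the silyl ether are inert at this temperature.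

Step 6
Reactants: 8 (1R)-1-[(2S,3S)-2-(1-bromoethenyl)-3-{[tert-butyl(dimethyl)silyl]oxy}-2,3-dihydro-1-benzofuran-5-yl]ethan-1-ol
Product: 9 (2S,3S)-2-(1-bromoethenyl)-5-[(1R)-1-hydroxyethyl]-2,3-dihydro-1-benzofuran-3-ol
Conditions: Bu4NF, AcOH, THF, 0 °C → rt
Reagents that add atoms: none
Why: Fluoride-induced cleavage of the secondary silyl ether, buffered with acetic acid so that no strongly basic species acts on the vinyl bromide; neither carbinol carbon is touched.

Step 7
Reactants: 9 (2S,3S)-2-(1-bromoethenyl)-5-[(1R)-1-hydroxyethyl]-2,3-dihydro-1-benzofuran-3-ol; 10 tiglic acid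
Product: 11 (1R)-1-[(2S,3S)-2-(1-bromoethenyl)-3-{[(2E)-2-methylbut-2-enoyl]oxy}-2,3-dihydro-1-benzofuran-5-yl]ethyl (2E)-2-methylbut-2-enoate
Conditions: 10 (3 equiv), N,N′-dicyclohexylcarbodiimide, 4-(dimethylamino)pyridine, CH2Cl2, 0 °C → rt
Reagents that add atoms: tiglic acid (10, two equivalents, one tigloyl group each), C/C=C(\C)C(=O)O
Why: Steglich esterification acylates both secondary benzylic alcohols at oxygen with retention at C3 and at the side-chain carbon, the E geometry of the acid is kept, and the trans ring leaves no hydrogen anti to the C3 ester, so base-induced elimination to the benzofuran is not favoured.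

Step 8
Reactants: 11 (1R)-1-[(2S,3S)-2-(1-bromoethenyl)-3-{[(2E)-2-methylbut-2-enoyl]oxy}-2,3-dihydro-1-benzofuran-5-yl]ethyl (2E)-2-methylbut-2-enoate
Product: 12 (1R)-1-[(2R,3S)-3-{[(2E)-2-methylbut-2-enoyl]oxy}-2-(3-oxoprop-1-en-2-yl)-2,3-dihydro-1-benzofuran-5-yl]ethyl (2E)-2-methylbut-2-enoate
Conditions: Pd(PPh3)4 (5 mol %), CO (3 bar), Bu3SnH (slow addition), toluene, 50 °C
Reagents that add atoms: carbon monoxide, [C-]#[O+]
Why: Palladium-catalysed reductive carbonylation (formylation) of an alkenyl bromide, in which oxidative addition to zerovalent palladium, CO insertion and hydride transfer from tin give the α-substituted acrolein without touching the two enoate esters, slow addition of the hydride limiting direct reduction of the C–Br bond and conjugate reduction of the enal; no stereocentre is involved (the descriptor at C2 changes from S to R only because the substituent priorities change).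

Compound list
1 | 4'-hydroxyacetophenone | CC(=O)c1ccc(O)cc1 | starting material
2 | 5-acetyl-2-hydroxybenzaldehyde | CC(=O)c1ccc(O)c(C=O)c1 | intermediate
3 | 5-acetyl-2-{[tert-butyl(dimethyl)silyl]oxy}benzaldehyde | CC(=O)c1ccc(O[Si](C)(C)C(C)(C)C)c(C=O)c1 | intermediate
4 | tributyl(propa-1,2-dien-1-yl)stannane (allenyltributylstannane) | C=C=C[Sn](CCCC)(CCCC)CCCC | starting material
5 | 1-{4-{[tert-butyl(dimethyl)silyl]oxy}-3-[(1R)-1-hydroxybuta-2,3-dien-1-yl]phenyl}ethan-1-one (not isolated) | C=C=C[C@@H](O)c1cc(C(C)=O)ccc1O[Si](C)(C)C(C)(C)C | intermediate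
6 | 1-{3-[(1R)-1-{[tert-butyl(dimethyl)silyl]oxy}buta-2,3-dien-1-yl]-4-hydroxyphenyl}ethan-1-one | C=C=C[C@@H](O[Si](C)(C)C(C)(C)C)c1cc(C(C)=O)ccc1O | intermediate
7 | 1-[(2S,3S)-2-(1-bromoethenyl)-3-{[tert-butyl(dimethyl)silyl]oxy}-2,3-dihydro-1-benzofuran-5-yl]ethan-1-one (trans) | C=C(Br)[C@H]1Oc2ccc(C(C)=O)cc2[C@@H]1O[Si](C)(C)C(C)(C)C | intermediate
8 | (1R)-1-[(2S,3S)-2-(1-bromoethenyl)-3-{[tert-butyl(dimethyl)silyl]oxy}-2,3-dihydro-1-benzofuran-5-yl]ethan-1-ol | C=C(Br)[C@H]1Oc2ccc([C@@H](C)O)cc2[C@@H]1O[Si](C)(C)C(C)(C)C | intermediate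
9 | (2S,3S)-2-(1-bromoethenyl)-5-[(1R)-1-hydroxyethyl]-2,3-dihydro-1-benzofuran-3-ol | C=C(Br)[C@H]1Oc2ccc([C@@H](C)O)cc2[C@@H]1O | intermediate
10 | tiglic acid, (2E)-2-methylbut-2-enoic acid | C/C=C(\C)C(=O)O | starting material
11 | (1R)-1-[(2S,3S)-2-(1-bromoethenyl)-3-{[(2E)-2-methylbut-2-enoyl]oxy}-2,3-dihydro-1-benzofuran-5-yl]ethyl (2E)-2-methylbut-2-enoate | C=C(Br)[C@H]1Oc2ccc([C@@H](C)OC(=O)/C(C)=C/C)cc2[C@@H]1OC(=O)/C(C)=C/C | intermediate
12 | (1R)-1-[(2R,3S)-3-{[(2E)-2-methylbut-2-enoyl]oxy}-2-(3-oxoprop-1-en-2-yl)-2,3-dihydro-1-benzofuran-5-yl]ethyl (2E)-2-methylbut-2-enoate | C=C(C=O)[C@H]1Oc2ccc([C@@H](C)OC(=O)/C(C)=C/C)cc2[C@@H]1OC(=O)/C(C)=C/C | target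

Total step count: 8. Longest linear sequence: 8 steps (1 → 12).

Steps most likely to fail

Step 4. Capture of the bromoallyl–palladium intermediate by acetate, or its β-elimination, may outrun ring closure, or the ring may close with poor facial selectivity at C2. The fallback would set out from 6: Hg(O2CCF3)2 in CH2Cl2 at 0 °C followed by aqueous NaCl should give, by anti oxymercuration of the inner allene double bond with the phenol as nucleophile, chloro{1-[(2S,3S)-5-acetyl-3-{[tert-butyl(dimethyl)silyl]oxy}-2,3-dihydro-1-benzofuran-2-yl]ethenyl}mercury F1. Bromodemercuration of F1 with Br2 in pyridine, with retention at the alkenyl carbon, would come back to the route at 7.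

Step 8. The tin hydride may reduce the carbon–bromine bond directly or reduce the enal in the conjugate sense, or zerovalent palladium may open the allylic C2–O1 bond. The fallback would set out from 11: Stille coupling with (tributylstannyl)methanol (Pd(PPh3)4, dioxane, 80 °C) should give the allylic alcohol (1R)-1-[(2R,3S)-2-(3-hydroxyprop-1-en-2-yl)-3-{[(2E)-2-methylbut-2-enoyl]oxy}-2,3-dihydro-1-benzofuran-5-yl]ethyl (2E)-2-methylbut-2-enoate F2. Oxidation of F2 with MnO2 in CH2Cl2 would come back to the route at 12.

Step 3. The silyl transfer may stay incomplete or turn intermolecular, the sodium alkoxide may enolise the methyl ketone, and the propargyl–allenyl regiochemistry on boron may erode. The fallback would set out from 5, isolated after the boron work-up: silylation with tBuMe2SiCl and imidazole in DMF should give the bis-silyl ether 1-{4-{[tert-butyl(dimethyl)silyl]oxy}-3-[(1R)-1-{[tert-butyl(dimethyl)silyl]oxy}buta-2,3-dien-1-yl]phenyl}ethan-1-one F3. Selective cleavage of the aryl silyl ether of F3 with KHF2 in MeOH would come back to the route at 6.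

Further compounds
F1 | step 4 | chloro{1-[(2S,3S)-5-acetyl-3-{[tert-butyl(dimethyl)silyl]oxy}-2,3-dihydro-1-benzofuran-2-yl]ethenyl}mercury | C=C([Hg]Cl)[C@H]1Oc2ccc(C(C)=O)cc2[C@@H]1O[Si](C)(C)C(C)(C)C
F2 | step 8 | (1R)-1-[(2R,3S)-2-(3-hydroxyprop-1-en-2-yl)-3-{[(2E)-2-methylbut-2-enoyl]oxy}-2,3-dihydro-1-benzofuran-5-yl]ethyl (2E)-2-methylbut-2-enoate | C=C(CO)[C@H]1Oc2ccc([C@@H](C)OC(=O)/C(C)=C/C)cc2[C@@H]1OC(=O)/C(C)=C/C
F3 | step 3 | 1-{4-{[tert-butyl(dimethyl)silyl]oxy}-3-[(1R)-1-{[tert-butyl(dimethyl)silyl]oxy}buta-2,3-dien-1-yl]phenyl}ethan-1-one | C=C=C[C@@H](O[Si](C)(C)C(C)(C)C)c1cc(C(C)=O)ccc1O[Si](C)(C)C(C)(C)C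
A1 | direct plan | 2-(3,3-dimethoxy-2-oxopropoxy)-5-[(1R)-1-hydroxyethyl]benzaldehyde | COC(OC)C(=O)COc1ccc([C@@H](C)O)cc1C=O
A2 | direct plan | 1-[(2S,3S)-3-hydroxy-5-[(1R)-1-hydroxyethyl]-2,3-dihydro-1-benzofuran-2-yl]-2,2-dimethoxyethan-1-one | COC(OC)C(=O)[C@H]1Oc2ccc([C@@H](C)O)cc2[C@@H]1O
A3 | direct plan | (2R,3S)-2-(3,3-dimethoxyprop-1-en-2-yl)-5-[(1R)-1-hydroxyethyl]-2,3-dihydro-1-benzofuran-3-ol | C=C(C(OC)OC)[C@H]1Oc2ccc([C@@H](C)O)cc2[C@@H]1O
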